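**Plan**
- Retrosynthesis first removes the acetate, the enone C=C (Wittig) and a temporary ester at C3′. It then cuts the C3′–C4′ and C1′–C6′ bonds of ring B together, leaving an allyl 4-aryloxyacetoacetate and 1,1-dimethoxypent-3-yn-2-one.
- This is possible because ring B is a catechol monoether whose ether carbon C1′ lies between the hydroxyl carbon C2′ and the enone-bearing C6′. C1′ can therefore enter as the sp3 O–CH2 carbon of a β-keto ester and C2′ as its ketone, so no aryl–oxygen coupling at a doubly flanked carbon is needed.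
- The O–CH2 bond is cut next (ring A phenol plus a 4-chloroacetoacetate), then the ring A C1–CO2H bond (directed metalation, CO2) and the carbinol–CH2 bond (Grignard), ending at 4-hydroxy-2-methoxybenzaldehyde.
- Forward: ring A is completed, its phenol is alkylated, ring B is annulated onto the ether carbon, and the C3′ ester, acetal and silyl groups are then exchanged for H, the E-enone, the acetate and the free acid.
- The single stereocentre (R, benzylic carbinol) comes from a Corey–Bakshi–Shibata reduction of the aryl isobutyl ketone; its C–O bond is never broken afterwards.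

Key step: step 13

Remark: ring A is numbered as the benzoic acid (C1 CO2H, C2 OMe, C3 carbinol arm, C6 aryloxy) and ring B as C1′ (ether carbon), C2′ (OH), C3′ (H), C4′ (CH3), C5′ (H), C6′ (enone arm); the carbinol centre is R in every intermediate because the order O > aryl > CH2 > H never changes.
Abbreviations in names: MOM = methoxymethyl, TBS = tert-butyldimethylsilyl, TMSE = 2-(trimethylsilyl)ethyl; "ring A oxy" = 4-[(1R)-1-(TBS-oxy)-3-methylbutyl]-3-methoxy-2-(TMSE-oxycarbonyl)phenoxy.

Step 1
Reactants: 1 4-hydroxy-2-methoxybenzaldehyde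
Product: 2 2-methoxy-4-(methoxymethoxy)benzaldehyde
Conditions: MOMCl, i-Pr2NEt, CH2Cl2, 0 °C to rt
Reagents that add atoms: chloromethyl methyl ether, COCCl
Why: Williamson-type O-alkylation of the acidic para-formyl phenol with the reactive α-chloro ether installs the MOM ether that later directs ring metalation.

Step 2
Reactants: 2 2-methoxy-4-(methoxymethoxy)benzaldehyde; 3 isobutylmagnesium bromide
Product: 4 rac-1-[2-methoxy-4-(methoxymethoxy)phenyl]-3-methylbutan-1-ol
Conditions: THF, −20 to 0 °C; aq. NH4Cl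
Reagents that add atoms: none
Why: Grignard addition to the aryl aldehyde forms the carbinol–CH2 bond; the racemic centre is erased in step 3 and reset in step 4.

Step 3
Reactants: 4 rac-1-[2-methoxy-4-(methoxymethoxy)phenyl]-3-methylbutan-1-ol
Product: 5 1-[2-methoxy-4-(methoxymethoxy)phenyl]-3-methylbutan-1-one
Conditions: Dess–Martin periodinane, CH2Cl2, rt
Reagents that add atoms: none
Why: Dess–Martin oxidation of a secondary benzylic alcohol to the aryl ketone runs under near-neutral conditions that leave the MOM acetal intact.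

Step 4
Reactants: 5 1-[2-methoxy-4-(methoxymethoxy)phenyl]-3-methylbutan-1-one
Product: 6 (1R)-1-[2-methoxy-4-(methoxymethoxy)phenyl]-3-methylbutan-1-ol
Conditions: (S)-2-methyl-CBS-oxazaborolidine (15 mol%), BH3·SMe2, THF, −20 °C; MeOH quench
Reagents that add atoms: none
Why: Corey–Bakshi–Shibata reduction, in which the (S)-oxazaborolidine binds the ketone with the ortho-substituted aryl group as the large substituent and, as with acetophenone-type ketones, should deliver hydride to give the R carbinol.

Step 5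
Reactants: 6 (1R)-1-[2-methoxy-4-(methoxymethoxy)phenyl]-3-methylbutan-1-ol
Product: 7 tert-butyl{(1R)-1-[2-methoxy-4-(methoxymethoxy)phenyl]-3-methylbutoxy}dimethylsilane
Conditions: TBSCl, imidazole, DMF, rt
Reagents that add atoms: tert-butyldimethylsilyl chloride, CC(C)(C)[Si](C)(C)Cl
Why: Imidazole-promoted O-silylation leaves the C–O bond and thus the R configuration untouched; the silyl ether tolerates alkyllithium and, unlike an ester, is not expelled by the para-phenoxide formed in step 10.

Step 6
Reactants: 7 tert-butyl{(1R)-1-[2-methoxy-4-(methoxymethoxy)phenyl]-3-methylbutoxy}dimethylsilane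
Product: 9 3-[(1R)-1-(TBS-oxy)-3-methylbutyl]-2-methoxy-6-(methoxymethoxy)benzoic acid, via aryllithium 8 (not isolated)
Conditions: s-BuLi, TMEDA, THF, −78 °C; CO2 (gas), −78 °C to rt; cold 0.5 M HCl to pH 3
Reagents that add atoms: carbon dioxide, O=C=O
Why: Directed ortho-metalation: the ring hydrogen between the methoxy and MOM-oxy groups is the most acidic and is flanked by two coordinating oxygens, so lithiation should occur there at −78 °C, where the hindered benzylic C–H next to the silyloxy group is not attacked, and CO2 traps the aryllithium.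

Step 7
Reactants: 9 3-[(1R)-1-(TBS-oxy)-3-methylbutyl]-2-methoxy-6-(methoxymethoxy)benzoic acid
Product: 10 TMSE 3-[(1R)-1-(TBS-oxy)-3-methylbutyl]-2-methoxy-6-(methoxymethoxy)benzoate
Conditions: 2-(trimethylsilyl)ethanol, PPh3, DIAD, THF, 0 °C to rt
Reagents that add atoms: 2-(trimethylsilyl)ethanol, C[Si](C)(C)CCO
Why: Mitsunobu esterification, in which the carboxylate acts as nucleophile toward the primary alkoxyphosphonium ion, so the hindrance at the 2,6-disubstituted acid carbonyl does not matter.

Step 8
Reactants: 10 TMSE 3-[(1R)-1-(TBS-oxy)-3-methylbutyl]-2-methoxy-6-(methoxymethoxy)benzoate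
Product: 12 TMSE 3-[(1R)-1-(TBS-oxy)-3-methylbutyl]-6-hydroxy-2-methoxybenzoate, via aryl trimethylsilyl ether 11 (not isolated)
Conditions: TMSOTf, 2,2′-bipyridyl, CH2Cl2, 0 °C to rt; then H2O, rt
Reagents that add atoms: none
Why: Silyl triflate–bipyridyl cleavage of an aromatic MOM ether (acetal exchange to the aryl TMS ether, then hydrolysis); the buffered non-protic medium avoids the protic acid that could ionise the electron-rich benzylic silyl ether, and the secondary TBS ether and TMSE ester should survive at 0 °C.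

Step 9
Reactants: 13 ethyl 4-chloro-3-oxobutanoate
Product: 14 prop-2-en-1-yl 4-chloro-3-oxobutanoate
Conditions: allyl alcohol (excess), toluene, 110 °C, ethanol distilled off
Reagents that add atoms: prop-2-en-1-ol, C=CCO
Why: Thermal transesterification of a β-keto ester (through the acylketene or its cyclic enol pathway), driven by removal of ethanol under neutral conditions that leave the C–Cl bond alone.

Step 10
Reactants: 12 TMSE 3-[(1R)-1-(TBS-oxy)-3-methylbutyl]-6-hydroxy-2-methoxybenzoate; 14 prop-2-en-1-yl 4-chloro-3-oxobutanoate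
Product: 15 prop-2-en-1-yl 4-(ring A oxy)-3-oxobutanoate
Conditions: NaH (2.1 equiv), THF–DMF, 0 °C to rt; aq. NH4Cl
Reagents that add atoms: none
Why: Williamson ether synthesis: the sodium phenoxide displaces the primary chloride next to the ketone while the second equivalent of NaH holds the keto ester as its enolate and so suppresses self-condensation; a silanolate is too poor a leaving group for the para-phenoxide to expel.

Step 11
Reactants: 16 methyl 2,2-dimethoxyacetate
Product: 17 N,2,2-trimethoxy-N-methylacetamide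
Conditions: MeNHOMe·HCl, i-PrMgCl, THF, −20 to 0 °C
Reagents that add atoms: N,O-dimethylhydroxylamine hydrochloride, CNOC.Cl
Why: Weinreb amide synthesis: the chloromagnesium amide formed from the hydrochloride and i-PrMgCl acylates at the activated dialkoxyacetate ester, and the chelated adduct does not react further.

Step 12
Reactants: 17 N,2,2-trimethoxy-N-methylacetamide; 18 prop-1-yn-1-ylmagnesium bromide
Product: 19 1,1-dimethoxypent-3-yn-2-one
Conditions: THF, −20 to 0 °C; aq. NH4Cl
Reagents that add atoms: none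
Why: Weinreb ketone synthesis: the alkynyl Grignard adds once to give a chelated magnesium adduct that collapses to the ynone only on quench, so over-addition is avoided and the acetal stays.

Step 13
Reactants: 15 prop-2-en-1-yl 4-(ring A oxy)-3-oxobutanoate; 19 1,1-dimethoxypent-3-yn-2-one
Product: 21 prop-2-en-1-yl 3-(ring A oxy)-4-(dimethoxymethyl)-2-hydroxy-6-methylbenzoate, via open-chain Michael adduct 20 (not isolated)
Conditions: Cs2CO3 (30 mol%), DMSO, rt to 50 °C
Reagents that add atoms: none
Why: Carbonate deprotonates only the doubly activated α-carbon of 15 (C3′), which adds in Michael fashion to the methyl-bearing alkyne carbon of 19 (C4′) to give 20; proton shifts in this vinylogous system allow E/Z equilibration and generate the enolate at the aryloxy-bearing γ-carbon (C1′), whose acidity is raised by the ether oxygen. That carbon attacks the acetal-flanked ketone (C6′) in a 6-(enolendo)-exo-trig aldol closure, the only six-membered carbocyclisation open to 20, and loss of water followed by enolisation of the C2′ ketone should aromatise ring B irreversibly. The closest known reaction type is the base-mediated Michael–aldol (3+3) benzannulation of β-keto esters with ynones to salicylates; a γ-aryloxy donor is a new substrate for it. No stereocentre is formed, and the benzylic centre of ring A is remote from every acidic site. The step needs regiocontrol, which the allyl ester secures by making C3′ the only Michael donor, and chemoselectivity for ketone aldol over Dieckmann attack on the ring A ester or closure through oxygen, which the electrophilic dialkoxy ketone and the hindered 2,6-disubstituted TMSE benzoate should secure.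

Step 14
Reactants: 21 prop-2-en-1-yl 3-(ring A oxy)-4-(dimethoxymethyl)-2-hydroxy-6-methylbenzoate
Product: 22 3-(ring A oxy)-4-(dimethoxymethyl)-2-hydroxy-6-methylbenzoic acid
Conditions: Pd(PPh3)4 (5 mol%), morpholine, THF, rt; cold pH 4 citrate wash
Reagents that add atoms: none
Why: Tsuji–Trost deallylation: zerovalent palladium ionises the allyl ester to a π-allyl complex that morpholine captures, freeing the hindered salicylic acid without attack at any carbonyl, so TMSE ester, acetal and silyl ether stay.

Step 15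
Reactants: 22 3-(ring A oxy)-4-(dimethoxymethyl)-2-hydroxy-6-methylbenzoic acid
Product: 23 2-(ring A oxy)-3-(dimethoxymethyl)-5-methylphenol
Conditions: Ag2CO3 (10 mol%), AcOH (5 mol%), DMSO, 120 °C
Reagents that add atoms: none
Why: Silver-catalysed protodecarboxylation of an ortho,ortho′-disubstituted benzoic acid (aryl–silver formation with loss of CO2, then protonation), for which the 2-hydroxy-6-methyl pattern is especially prone; ring A carries an ester, not a free acid, and is inert.

Step 16
Reactants: 23 2-(ring A oxy)-3-(dimethoxymethyl)-5-methylphenol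
Product: 24 2-(ring A oxy)-3-hydroxy-5-methylbenzaldehyde
Conditions: pyridinium p-toluenesulfonate (10 mol%), acetone–H2O, rt
Reagents that add atoms: water, O
Why: Acid-catalysed hydrolysis of an aryl dimethyl acetal, which under pyridinium tosylate is far faster than cleavage of the secondary TBS ether or the TMSE ester.

Step 17
Reactants: 24 2-(ring A oxy)-3-hydroxy-5-methylbenzaldehyde; 25 1-(triphenyl-λ5-phosphanylidene)propan-2-one
Product: 26 (3E)-4-[2-(ring A oxy)-3-hydroxy-5-methylphenyl]but-3-en-2-one
Conditions: toluene, 90 °C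
Reagents that add atoms: none
Why: Wittig olefination with a ketone-stabilised ylide, whose reversible addition leads to the E-enone; the ylide is too weakly basic to be consumed by the phenol, which is meta to the aldehyde and cannot cyclise onto the enone.

Step 18
Reactants: 26 (3E)-4-[2-(ring A oxy)-3-hydroxy-5-methylphenyl]but-3-en-2-one
Product: 27 6-{2-hydroxy-4-methyl-6-[(1E)-3-oxobut-1-en-1-yl]phenoxy}-3-[(1R)-1-hydroxy-3-methylbutyl]-2-methoxybenzoic acid
Conditions: TBAF (5 equiv), THF, 0 °C to rt; dilute aq. HCl to pH 3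
Reagents that add atoms: none
Why: Fluoride-induced desilylation: fluoride cleaves the Si–O bond of the TBS ether and attacks silicon of the TMSE ester to fragment it (ethene, Me3SiF), so the hindered acid is freed without hydrolysis and the C–O bond of the stereocentre is not touched.

Step 19
Reactants: 27 6-{2-hydroxy-4-methyl-6-[(1E)-3-oxobut-1-en-1-yl]phenoxy}-3-[(1R)-1-hydroxy-3-methylbutyl]-2-methoxybenzoic acid
Product: 28 6-{2-(acetyloxy)-4-methyl-6-[(1E)-3-oxobut-1-en-1-yl]phenoxy}-3-[(1R)-1-(acetyloxy)-3-methylbutyl]-2-methoxybenzoic acid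
Conditions: Ac2O, pyridine, DMAP (10 mol%), CH2Cl2, 0 °C to rt; then H2O
Reagents that add atoms: acetic anhydride, CC(=O)OC(C)=O
Why: DMAP-catalysed acetylation of the secondary alcohol and the phenol with retention at carbon; any mixed anhydride at the hindered acid is hydrolysed at its acetyl carbonyl on aqueous work-up.

Step 20
Reactants: 28 6-{2-(acetyloxy)-4-methyl-6-[(1E)-3-oxobut-1-en-1-yl]phenoxy}-3-[(1R)-1-(acetyloxy)-3-methylbutyl]-2-methoxybenzoic acid
Product: 29 3-[(1R)-1-(acetyloxy)-3-methylbutyl]-6-{2-hydroxy-4-methyl-6-[(1E)-3-oxobut-1-en-1-yl]phenoxy}-2-methoxybenzoic acid (CNP0281268.2)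
Conditions: NH4OAc, MeOH–H2O, rt
Reagents that add atoms: none
Why: Chemoselective methanolysis (transesterification) of the aryl acetate under neutral ammonium acetate buffering: phenoxide is a far better leaving group than the secondary alkoxide, so the benzylic acetate, enone and acid should remain.

**Compound list**
1 | 4-hydroxy-2-methoxybenzaldehyde | COc1cc(O)ccc1C=O | starting material
2 | 2-methoxy-4-(methoxymethoxy)benzaldehyde | COCOc1ccc(C=O)c(OC)c1 | intermediate
3 | isobutylmagnesium bromide | CC(C)C[Mg]Br | starting material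
4 | rac-1-[2-methoxy-4-(methoxymethoxy)phenyl]-3-methylbutan-1-ol | COCOc1ccc(C(O)CC(C)C)c(OC)c1 | intermediate
5 | 1-[2-methoxy-4-(methoxymethoxy)phenyl]-3-methylbutan-1-one | COCOc1ccc(C(=O)CC(C)C)c(OC)c1 | intermediate
6 | (1R)-1-[2-methoxy-4-(methoxymethoxy)phenyl]-3-methylbutan-1-ol | COCOc1ccc([C@@H](CC(C)C)O)c(OC)c1 | intermediate
7 | tert-butyl{(1R)-1-[2-methoxy-4-(methoxymethoxy)phenyl]-3-methylbutoxy}dimethylsilane | COCOc1ccc([C@@H](CC(C)C)O[Si](C)(C)C(C)(C)C)c(OC)c1 | intermediate
8 | {3-[(1R)-1-(TBS-oxy)-3-methylbutyl]-2-methoxy-6-(methoxymethoxy)phenyl}lithium | COCOc1ccc([C@@H](CC(C)C)O[Si](C)(C)C(C)(C)C)c(OC)c1[Li] | intermediate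
9 | 3-[(1R)-1-(TBS-oxy)-3-methylbutyl]-2-methoxy-6-(methoxymethoxy)benzoic acid | COCOc1ccc([C@@H](CC(C)C)O[Si](C)(C)C(C)(C)C)c(OC)c1C(=O)O | intermediate
10 | TMSE 3-[(1R)-1-(TBS-oxy)-3-methylbutyl]-2-methoxy-6-(methoxymethoxy)benzoate | COCOc1ccc([C@@H](CC(C)C)O[Si](C)(C)C(C)(C)C)c(OC)c1C(=O)OCC[Si](C)(C)C | intermediate
11 | TMSE 3-[(1R)-1-(TBS-oxy)-3-methylbutyl]-2-methoxy-6-[(trimethylsilyl)oxy]benzoate | C[Si](C)(C)Oc1ccc([C@@H](CC(C)C)O[Si](C)(C)C(C)(C)C)c(OC)c1C(=O)OCC[Si](C)(C)C | intermediate
12 | TMSE 3-[(1R)-1-(TBS-oxy)-3-methylbutyl]-6-hydroxy-2-methoxybenzoate | Oc1ccc([C@@H](CC(C)C)O[Si](C)(C)C(C)(C)C)c(OC)c1C(=O)OCC[Si](C)(C)C | intermediate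
13 | ethyl 4-chloro-3-oxobutanoate | CCOC(=O)CC(=O)CCl | starting material
14 | prop-2-en-1-yl 4-chloro-3-oxobutanoate | C=CCOC(=O)CC(=O)CCl | intermediate
15 | prop-2-en-1-yl 4-(ring A oxy)-3-oxobutanoate | C=CCOC(=O)CC(=O)COc1ccc([C@@H](CC(C)C)O[Si](C)(C)C(C)(C)C)c(OC)c1C(=O)OCC[Si](C)(C)C | intermediate
16 | methyl 2,2-dimethoxyacetate | COC(OC)C(=O)OC | starting material
17 | N,2,2-trimethoxy-N-methylacetamide | COC(OC)C(=O)N(C)OC | intermediate
18 | prop-1-yn-1-ylmagnesium bromide | CC#C[Mg]Br | starting material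
19 | 1,1-dimethoxypent-3-yn-2-one | CC#CC(=O)C(OC)OC | intermediate
20 | prop-2-en-1-yl 2-[(ring A oxy)acetyl]-6,6-dimethoxy-3-methyl-5-oxohex-3-enoate (alkene isomers and enol tautomers) | C=CCOC(=O)C(C(=O)COc1ccc([C@@H](CC(C)C)O[Si](C)(C)C(C)(C)C)c(OC)c1C(=O)OCC[Si](C)(C)C)C(C)=CC(=O)C(OC)OC | intermediate
21 | prop-2-en-1-yl 3-(ring A oxy)-4-(dimethoxymethyl)-2-hydroxy-6-methylbenzoate | C=CCOC(=O)c1c(C)cc(C(OC)OC)c(Oc2ccc([C@@H](CC(C)C)O[Si](C)(C)C(C)(C)C)c(OC)c2C(=O)OCC[Si](C)(C)C)c1O | intermediate
22 | 3-(ring A oxy)-4-(dimethoxymethyl)-2-hydroxy-6-methylbenzoic acid | OC(=O)c1c(C)cc(C(OC)OC)c(Oc2ccc([C@@H](CC(C)C)O[Si](C)(C)C(C)(C)C)c(OC)c2C(=O)OCC[Si](C)(C)C)c1O | intermediate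
23 | 2-(ring A oxy)-3-(dimethoxymethyl)-5-methylphenol | Cc1cc(O)c(Oc2ccc([C@@H](CC(C)C)O[Si](C)(C)C(C)(C)C)c(OC)c2C(=O)OCC[Si](C)(C)C)c(C(OC)OC)c1 | intermediate
24 | 2-(ring A oxy)-3-hydroxy-5-methylbenzaldehyde | Cc1cc(O)c(Oc2ccc([C@@H](CC(C)C)O[Si](C)(C)C(C)(C)C)c(OC)c2C(=O)OCC[Si](C)(C)C)c(C=O)c1 | intermediate
25 | 1-(triphenyl-λ5-phosphanylidene)propan-2-one | CC(=O)C=P(c1ccccc1)(c1ccccc1)c1ccccc1 | starting material
26 | (3E)-4-[2-(ring A oxy)-3-hydroxy-5-methylphenyl]but-3-en-2-one | Cc1cc(O)c(Oc2ccc([C@@H](CC(C)C)O[Si](C)(C)C(C)(C)C)c(OC)c2C(=O)OCC[Si](C)(C)C)c(/C=C/C(C)=O)c1 | intermediate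
27 | 6-{2-hydroxy-4-methyl-6-[(1E)-3-oxobut-1-en-1-yl]phenoxy}-3-[(1R)-1-hydroxy-3-methylbutyl]-2-methoxybenzoic acid | Cc1cc(O)c(Oc2ccc([C@@H](CC(C)C)O)c(OC)c2C(=O)O)c(/C=C/C(C)=O)c1 | intermediate
28 | 6-{2-(acetyloxy)-4-methyl-6-[(1E)-3-oxobut-1-en-1-yl]phenoxy}-3-[(1R)-1-(acetyloxy)-3-methylbutyl]-2-methoxybenzoic acid | Cc1cc(OC(C)=O)c(Oc2ccc([C@@H](CC(C)C)OC(C)=O)c(OC)c2C(=O)O)c(/C=C/C(C)=O)c1 | intermediate
29 | 3-[(1R)-1-(acetyloxy)-3-methylbutyl]-6-{2-hydroxy-4-methyl-6-[(1E)-3-oxobut-1-en-1-yl]phenoxy}-2-methoxybenzoic acid (CNP0281268.2) | COc1c([C@@H](CC(C)C)OC(C)=O)ccc(Oc2c(O)cc(C)cc2/C=C/C(C)=O)c1C(=O)O | target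

**Step count**
Total steps: 20. Longest linear sequence: 17 (steps 1–8, 10, 13–20); steps 9 and 11–12 are side branches.

**Steps most likely to fail**

Step 13 (benzannulation). The ynone may isomerise or oligomerise under carbonate, or the unsaturated Michael adduct may close through oxygen (pyran or pyranone formation) instead of through the aryloxy-bearing carbon. The fallback forms the same two ring bonds one oxidation level lower and in separate operations. Setting out from 15, Weinreb amide 17 would be treated with prop-1-en-1-ylmagnesium bromide to give (E)-1,1-dimethoxypent-3-en-2-one F1. Robinson-type Michael–aldol condensation of 15 with F1 (K2CO3 in MeCN, pyrrolidinium acetate if the aldol condensation lags) should give prop-2-en-1-yl 3-(ring A oxy)-4-(dimethoxymethyl)-6-methyl-2-oxocyclohex-3-ene-1-carboxylate F2, the normal outcome for β-keto esters and enones. Deprotonation of its β-keto ester (NaH) and selenenylation with PhSeCl, which should enter anti to the neighbouring methyl group, would give the 1-(phenylselanyl) derivative F3. Oxidation with H2O2 to the selenoxide F4 would then trigger syn-elimination toward C6 and tautomerisation of the dienone to the phenol, returning to salicylate 21.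

Step 10 (phenol alkylation). The chloro keto ester may self-condense, and substitution by the hydrogen-bonded, ester-flanked phenoxide may be slow. The fallback makes the ether bond with a two-carbon electrophile and builds the keto ester afterwards. Setting out from phenol 12, allyl bromoacetate and K2CO3 in acetone should give prop-2-en-1-yl (ring A oxy)acetate F5. Deallylation with zerovalent palladium (Pd(PPh3)4, morpholine) would give (ring A oxy)acetic acid F6, and 1,1′-carbonyldiimidazole would give 1-[(ring A oxy)acetyl]imidazole F7. Decarboxylative Claisen condensation of F7 with the magnesium salt of monoallyl malonate, Mg(O2CCH2CO2CH2CH=CH2)2, returns to β-keto ester 15.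

Step 6 (metalation–carboxylation). The alkyllithium may metalate the silyloxy-bearing benzylic carbon (silyl migration, erosion of the stereocentre) or attack silicon. The fallback installs the carboxyl group before silylation. Setting out from carbinol 6, n-BuLi (2.5 equiv, THF, −78 to 0 °C) would first form the lithium alkoxide, which cannot be metalated at the carbinol carbon, and then the ring-lithiated alkoxide F8. CO2 would give 3-[(1R)-1-hydroxy-3-methylbutyl]-2-methoxy-6-(methoxymethoxy)benzoic acid F9. Promoter-free esterification of the acid with 2-(trimethylsilyl)ethyl 2,2,2-trichloroacetimidate in hot toluene should give the TMSE hydroxy ester F10, and silylation (TBSOTf, 2,6-lutidine) returns to ester 10.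

Further compounds
F1 | step 13 | (E)-1,1-dimethoxypent-3-en-2-one | C/C=C/C(=O)C(OC)OC
F2 | step 13 | prop-2-en-1-yl 3-(ring A oxy)-4-(dimethoxymethyl)-6-methyl-2-oxocyclohex-3-ene-1-carboxylate (ring diastereomers) | C=CCOC(=O)C1C(C)CC(C(OC)OC)=C(Oc2ccc([C@@H](CC(C)C)O[Si](C)(C)C(C)(C)C)c(OC)c2C(=O)OCC[Si](C)(C)C)C1=O
F3 | step 13 | prop-2-en-1-yl 3-(ring A oxy)-4-(dimethoxymethyl)-6-methyl-2-oxo-1-(phenylselanyl)cyclohex-3-ene-1-carboxylate | C=CCOC(=O)C1([Se]c2ccccc2)C(C)CC(C(OC)OC)=C(Oc3ccc([C@@H](CC(C)C)O[Si](C)(C)C(C)(C)C)c(OC)c3C(=O)OCC[Si](C)(C)C)C1=O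
F4 | step 13 | prop-2-en-1-yl 3-(ring A oxy)-4-(dimethoxymethyl)-6-methyl-2-oxo-1-(phenylseleninyl)cyclohex-3-ene-1-carboxylate | C=CCOC(=O)C1([Se](=O)c2ccccc2)C(C)CC(C(OC)OC)=C(Oc3ccc([C@@H](CC(C)C)O[Si](C)(C)C(C)(C)C)c(OC)c3C(=O)OCC[Si](C)(C)C)C1=O
F5 | step 10 | prop-2-en-1-yl (ring A oxy)acetate | C=CCOC(=O)COc1ccc([C@@H](CC(C)C)O[Si](C)(C)C(C)(C)C)c(OC)c1C(=O)OCC[Si](C)(C)C
F6 | step 10 | (ring A oxy)acetic acid | OC(=O)COc1ccc([C@@H](CC(C)C)O[Si](C)(C)C(C)(C)C)c(OC)c1C(=O)OCC[Si](C)(C)C
F7 | step 10 | 1-[(ring A oxy)acetyl]-1H-imidazole | O=C(COc1ccc([C@@H](CC(C)C)O[Si](C)(C)C(C)(C)C)c(OC)c1C(=O)OCC[Si](C)(C)C)n1ccnc1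
F8 | step 6 | lithium (1R)-1-[3-lithio-2-methoxy-4-(methoxymethoxy)phenyl]-3-methylbutan-1-olate | COCOc1ccc([C@@H](CC(C)C)O[Li])c(OC)c1[Li]
F9 | step 6 | 3-[(1R)-1-hydroxy-3-methylbutyl]-2-methoxy-6-(methoxymethoxy)benzoic acid | COCOc1ccc([C@@H](CC(C)C)O)c(OC)c1C(=O)O
F10 | step 6 | TMSE 3-[(1R)-1-hydroxy-3-methylbutyl]-2-methoxy-6-(methoxymethoxy)benzoate | COCOc1ccc([C@@H](CC(C)C)O)c(OC)c1C(=O)OCC[Si](C)(C)C
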